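The earlier runs and the new flask were generated by integration for substances that don't exist; noise was put on by code.

At early times nearly all of what has gone into the zeta run is still substrate: 8.1 % of the charge stands against the fraction 8.89 % fed by 8.00 min.

all flasks: substrate 0.061 M (fed, over 1.5 h)

| run | acid | remark | time |
|---|---|---|---|
| zeta | 2.6 mM | run made earlier; the fed solution adds 0.25 times the starting volume |  |
| theta | 4 mM | run made earlier; the fed solution adds 0.25 times the starting volume |  |
| flask | 1.83 mM | the fed solution adds 0.25 times the starting volume | 1.5 h |

| run | time / min | substrate / % | product / % |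
|---|---|---|---|
| zeta | 8.00 | 8.1 | 0.9 |
| zeta | 20.0 | 14.8 | 4.7 |
| zeta | 50.0 | 27.3 | 17.3 |
| zeta | 120 | 17.4 | 52.0 |
| theta | 8.00 | 7.7 | 0.2 |
| theta | 20.0 | 14.8 | 5.4 |
| theta | 50.0 | 22.7 | 22.9 |
| theta | 120 | 10.7 | 62.8 |

(standard deviation of a reading: 0.5 percentage points)

- acid is the free proton; pH is minus the decimal logarithm of its molar concentration
- every charge counts on the volume at the start, and the solution that is fed holds the whole dose
- the analysis behind the earlier runs scatters by 0.5 percentage points, standard deviation
- what has gone from substrate into another species counts as reacted, even if it can come back
- percentages count the whole charge, also what has not yet gone in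

* part of the substrate that has reacted at 1.5 h
* pH of the solution at 1.5 h

1. I turn the question round. Survival is the substrate present over the fraction of the charge fed so far, and the even case, the zero of my scale, is a survival of 0.5. At 1.5 h the fed fraction is whole, so for less than 0.5 of the charge to have reacted in the flask, its survival must still be above 0.5 at that time.

2. Reading the logarithm of survival between 20.0 min and 50.0 min, I find it crosses 0.5 at 48.3 min in the zeta run and 37.6 min in the theta run.

3. I take the reciprocal of this time as a pseudo-first-order loss constant, up to a factor, and run it straight in acid. That gives 57.2 min for the even time of the flask, the moment its substrate is 0.5 of what has gone in. This is shorter than the dosing time 90 min, so I commit to more than 0.5 of the charge reacted.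

4. The forecast gives 62 % (58 % to 66 %) and pH 2.83 (2.78 to 2.9), with the ground “Acid appears not to be consumed”.

The flask gives 60.4 % reacted and pH 2.83, and at 1.50 h it holds 29.7 % as dormant form beside 30.7 % as product.

    substrate + acid → weak acid + acid + product (k = 8.10 M⁻¹ min⁻¹)
    weak acid ⇌ conjugate base + acid, settled at all times (K = 2.00 × 10⁻¹⁰ M)
    substrate → weak acid + product (k = 3.70 × 10⁻⁴ min⁻¹)
    substrate ⇌ dormant form (K = 2.40, k = 0.0160 min⁻¹)

A line in the logarithm of survival, drawn between the flask's substrate at 0.750 h and at 1.50 h, puts the flask's even time at about 60.7 min, against my 57.2 min.

For the neighbour with 4.6 × 10⁻⁴ M of acid, the same line gives an even time of 85.4 min, a little shorter than 90 min, which puts it close to even. That neighbour gives 47.3 %, on the other side of even by 2.7 percentage points.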